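Digriseophene A is cut at both aryl ketone bonds and then through both rings A (ring A: C1 ketone-bearing, C2 and C6 hydroxyl, C3 bridge, C4 methoxy, C5 H). In each ring A the bridge-bearing C3 and the methoxy-bearing C4 are the two carbons of a methyl ynol ether, so the C3–CH2–C3' unit with both C4 methoxy groups is one molecule of 1,5-dimethoxypenta-1,4-diyne. A twofold Danheiser benzannulation with 3-(benzyloxy)cyclobutenone builds both rings A around this skipped diyne in one operation and leaves O2 free, O4 methylated and O6 benzylated. The free phenols then carry the ring-B acyl groups to C1 by esterification and Fries shift, and hydrogenolysis ends the route.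

Key step: step 6

Remark: the target has no stereocentre and no configurationally stable axis, so the question of a single enantiomer does not arise and no step needs stereocontrol.

Step 1
Reactants: 1 chloroacetaldehyde dimethyl acetal
Product: 3 methoxyacetylene, via sodium methoxyacetylide 2 (not isolated)
Conditions: NaNH2 (3.1 equiv), liq. NH3, −33 °C; NH3 off; cold satd aq NaCl; distil (bp 23 °C) into THF at −78 °C
Reagents that add atoms: none
Why: Base-induced loss of methanol and then of HCl from the α-chloro acetal, followed by deprotonation, is the standard α-halo acetal route to a 1-alkoxyalkyne, and water releases the volatile alkyne from its sodium salt.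

Step 2
Reactants: 3 methoxyacetylene; 4 paraformaldehyde
Product: 6 3-methoxyprop-2-yn-1-ol, via lithium methoxyacetylide 5 (not isolated)
Conditions: n-BuLi, THF, −78 °C; (CH2O)n, −78 °C → rt; H2O quench; Et3N-deactivated silica
Reagents that add atoms: none
Why: Hydroxymethylation of a lithium acetylide by 1,2-addition to formaldehyde is routine for alkoxyacetylides, and the non-acidic work-up avoids hydration or Meyer–Schuster-type rearrangement of the ynol ether carbinol.

Step 3
Reactants: 6 3-methoxyprop-2-yn-1-ol
Product: 7 3-bromo-1-methoxyprop-1-yne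
Conditions: CBr4, PPh3, 2,6-lutidine (0.1 equiv), CH2Cl2, −30 → 0 °C; pentane, filter through basic alumina; use at once as a cold solution
Reagents that add atoms: carbon tetrabromide, BrC(Br)(Br)Br
Why: The Appel reaction converts the primary alcohol through its alkoxyphosphonium salt into the bromide by SN2 attack under essentially neutral conditions that the acid-labile ynol ether should tolerate.

Step 4
Reactants: 3 methoxyacetylene; 7 3-bromo-1-methoxyprop-1-yne
Product: 9 1,5-dimethoxypenta-1,4-diyne, via (methoxyethynyl)magnesium bromide 8 (not isolated)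
Conditions: EtMgBr, THF, 0 °C; CuBr·SMe2 (10 mol %), then 7, −20 °C → rt; H2O quench; Et3N-deactivated silica, store cold
Reagents that add atoms: none
Why: Copper(I)-catalysed coupling of an alkynyl Grignard reagent with a primary propargylic bromide is the standard entry to skipped diynes, attack at the unhindered CH2 being favoured and the weakly basic magnesium acetylide limiting prototropic shift of the doubly propargylic CH2.

Step 5
Reactants: 10 3-ethoxycyclobut-2-en-1-one
Product: 11 3-(benzyloxy)cyclobut-2-en-1-one
Conditions: BnOH (3 equiv), PPTS (5 mol %), PhMe, 45 °C, reduced pressure (EtOH removed)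
Reagents that add atoms: benzyl alcohol, OCc1ccccc1
Why: Acid-catalysed addition–elimination at C3 of the vinylogous ester (transetherification, the alcohol counterpart of its known hydrolysis to cyclobutane-1,3-dione) is driven to the benzyl ether by removal of ethanol.

Step 6
Reactants: 9 1,5-dimethoxypenta-1,4-diyne; 11 3-(benzyloxy)cyclobut-2-en-1-one (two molecules per diyne)
Product: 14 2,2'-methylenebis[5-(benzyloxy)-3-methoxyphenol], via vinylketene 12 (not isolated), via monoannulated phenol 13 (not isolated)
Conditions: 11 (4 equiv, two portions), degassed PhMe (0.3 M), sealed tube, 80 → 110 °C; then K2CO3 (cat.), MeOH, rt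
Reagents that add atoms: none
Why: Proposed new method: heating opens cyclobutenone 11 by four-electron electrocyclic ring opening to vinylketene 12, the nucleophilic bridge-side carbon of one ynol ether of 9 attacks the ketene carbon in a [2+2] cycloaddition, and the 4-vinylcyclobutenone so formed opens in a second four-electron step to a dienylketene. Each ring A is then closed by thermal disrotatory six-electron electrocyclisation (C1–C2 bond) and tautomerisation of the cyclohexadienone to the phenol, which gives 13 after the first ynol ether and 14 after the second. The closest known reaction type is the Danheiser benzannulation of cyclobutenones with alkoxy- or silyloxyalkynes to resorcinol monoethers; new here are its twofold use on a 1,4-diyne carrying two ynol ethers and the 3-alkoxy group on the cyclobutenone. No stereocentre is formed, so no stereocontrol element is needed. The selectivity required is the orientation of the [2+2] step, which the polarisation of the ynol ether fixes (oxygen-bearing carbon to the ketene α-carbon, bridge-side carbon to the ketene carbon), so that each ring carries OH at C2, OMe at C4 and OBn at C6. A methyl ynol ether has no β-hydrogen for retro-ene loss of alkene at these temperatures, and the excess of 11 with the final catalytic methanolysis returns any phenol that a vinylketene has O-acylated.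

Step 7
Reactants: 15 methyl orsellinate
Product: 16 methyl 4-(benzyloxy)-2-hydroxy-6-methylbenzoate
Conditions: BnBr (1.05 equiv), K2CO3, acetone, reflux
Reagents that add atoms: benzyl bromide, BrCc1ccccc1
Why: Williamson etherification should occur at the 4-OH only, because the 2-OH is held in a hydrogen bond to the ester carbonyl and is much less nucleophilic.

Step 8
Reactants: 16 methyl 4-(benzyloxy)-2-hydroxy-6-methylbenzoate
Product: 17 methyl 4-(benzyloxy)-2-methoxy-6-methylbenzoate
Conditions: MeI (3 equiv), K2CO3, DMF, 50 °C
Reagents that add atoms: iodomethane, CI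
Why: Williamson methylation of the remaining chelated phenol proceeds under the more forcing conditions of a dipolar aprotic solvent and excess methyl iodide.

Step 9
Reactants: 17 methyl 4-(benzyloxy)-2-methoxy-6-methylbenzoate
Product: 18 4-(benzyloxy)-2-methoxy-6-methylbenzoic acid
Conditions: KOH (5 equiv), DMSO–H2O (4:1), 90 °C; then cold 1 M HCl to pH 2
Reagents that add atoms: potassium hydroxide, [K+].[OH-]
Why: Saponification of the di-ortho-substituted benzoate needs poorly solvated hydroxide and heat, both ether groups are inert to base, and cold acidification avoids decarboxylation of the electron-rich acid.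

Step 10
Reactants: 14 2,2'-methylenebis[5-(benzyloxy)-3-methoxyphenol]; 18 4-(benzyloxy)-2-methoxy-6-methylbenzoic acid (two molecules per bisphenol)
Product: 20 methylenebis[5-(benzyloxy)-3-methoxy-2,1-phenylene] bis[4-(benzyloxy)-2-methoxy-6-methylbenzoate], via 4-(benzyloxy)-2-methoxy-6-methylbenzoyl chloride 19 (not isolated)
Conditions: 18, (COCl)2, DMF (cat.), CH2Cl2, 0 °C → rt, evaporate; then 14, Et3N, DMAP (0.2 equiv), CH2Cl2, 0 °C → rt
Reagents that add atoms: none
Why: The acid chloride made by Vilsmeier-type activation O-acylates both phenols under DMAP nucleophilic catalysis (Einhorn-type esterification), and without a Lewis acid no C-acylation of the electron-rich rings is expected.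

Step 11
Reactants: 20 bis-ester
Product: 21 3,3'-methylenebis{[6-(benzyloxy)-2-hydroxy-4-methoxyphenyl][4-(benzyloxy)-2-methoxy-6-methylphenyl]methanone}
Conditions: TiCl4 (3 equiv), CH2Cl2, −40 → 0 °C, short reaction time; cold 1 M HCl quench
Reagents that add atoms: none
Why: In this Fries rearrangement the titanium-bound ester ionises easily to the 2,4-dialkoxy-6-methylbenzoyl cation, which the titanium aryloxide takes back at the only open ortho carbon C1 (para to OMe, product held as a six-membered titanium chelate), whereas the open para carbon C5 lies between two alkoxy groups and offers no chelate.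

Step 12
Reactants: 21 tetra-O-benzyl bis-benzophenone
Product: 22 Digriseophene A
Conditions: H2 (1 atm), 10% Pd/C, EtOAc–MeOH (1:1), rt
Reagents that add atoms: none
Why: Catalytic hydrogenolysis should remove the four aryl benzyl ethers, while the di-ortho-substituted, hydrogen-bonded diaryl ketones and the diarylmethane bridge resist reduction under these mild conditions.

Compound list
1 | chloroacetaldehyde dimethyl acetal (2-chloro-1,1-dimethoxyethane) | COC(CCl)OC | starting material
2 | sodium methoxyacetylide | [Na]C#COC | intermediate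
3 | methoxyacetylene (methoxyethyne), kept as a cold THF solution | COC#C | intermediate
4 | paraformaldehyde (source of formaldehyde) | C=O | starting material
5 | lithium methoxyacetylide | [Li]C#COC | intermediate
6 | 3-methoxyprop-2-yn-1-ol | COC#CCO | intermediate
7 | 3-bromo-1-methoxyprop-1-yne | COC#CCBr | intermediate
8 | (methoxyethynyl)magnesium bromide | COC#C[Mg]Br | intermediate
9 | 1,5-dimethoxypenta-1,4-diyne | COC#CCC#COC | intermediate
10 | 3-ethoxycyclobut-2-en-1-one | CCOC1=CC(=O)C1 | starting material
11 | 3-(benzyloxy)cyclobut-2-en-1-one | O=C1C=C(OCc2ccccc2)C1 | intermediate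
12 | 3-(benzyloxy)buta-1,3-dien-1-one (vinylketene) | C=C(OCc1ccccc1)C=C=O | intermediate
13 | 5-(benzyloxy)-3-methoxy-2-(3-methoxyprop-2-yn-1-yl)phenol (monoannulated phenol) | COC#CCc1c(OC)cc(OCc2ccccc2)cc1O | intermediate
14 | 2,2'-methylenebis[5-(benzyloxy)-3-methoxyphenol] | COc1cc(OCc2ccccc2)cc(O)c1Cc1c(OC)cc(OCc2ccccc2)cc1O | intermediate
15 | methyl orsellinate (methyl 2,4-dihydroxy-6-methylbenzoate) | COC(=O)c1c(C)cc(O)cc1O | starting material
16 | methyl 4-(benzyloxy)-2-hydroxy-6-methylbenzoate | COC(=O)c1c(C)cc(OCc2ccccc2)cc1O | intermediate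
17 | methyl 4-(benzyloxy)-2-methoxy-6-methylbenzoate | COC(=O)c1c(C)cc(OCc2ccccc2)cc1OC | intermediate
18 | 4-(benzyloxy)-2-methoxy-6-methylbenzoic acid | COc1cc(OCc2ccccc2)cc(C)c1C(=O)O | intermediate
19 | 4-(benzyloxy)-2-methoxy-6-methylbenzoyl chloride | COc1cc(OCc2ccccc2)cc(C)c1C(Cl)=O | intermediate
20 | methylenebis[5-(benzyloxy)-3-methoxy-2,1-phenylene] bis[4-(benzyloxy)-2-methoxy-6-methylbenzoate] (bis-ester) | COc1cc(OCc2ccccc2)cc(OC(=O)c2c(C)cc(OCc3ccccc3)cc2OC)c1Cc1c(OC)cc(OCc2ccccc2)cc1OC(=O)c1c(C)cc(OCc2ccccc2)cc1OC | intermediate
21 | 3,3'-methylenebis{[6-(benzyloxy)-2-hydroxy-4-methoxyphenyl][4-(benzyloxy)-2-methoxy-6-methylphenyl]methanone} | COc1cc(OCc2ccccc2)c(C(=O)c2c(C)cc(OCc3ccccc3)cc2OC)c(O)c1Cc1c(OC)cc(OCc2ccccc2)c(C(=O)c2c(C)cc(OCc3ccccc3)cc2OC)c1O | intermediate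
22 | Digriseophene A, 3,3'-methylenebis[(2,6-dihydroxy-4-methoxyphenyl)(4-hydroxy-2-methoxy-6-methylphenyl)methanone] | COc1cc(O)c(C(=O)c2c(C)cc(O)cc2OC)c(O)c1Cc1c(OC)cc(O)c(C(=O)c2c(C)cc(O)cc2OC)c1O | target

Total step count: 12. Longest linear sequence: 8 (steps 1, 2, 3, 4, 6, 10, 11, 12).

Steps most likely to fail

Step 6 (Proposed new method). The donor-stabilised cyclobutenone may open so slowly that thermal isomerisation or oligomerisation of the skipped diyne outruns the cycloaddition. The phenol formed in the first annulation may also add across the neighbouring ynol ether before the second annulation, and vinylketene may be lost to O-acylation. The fallback uses known chemistry only and builds the bridge last. It sets out from acid chloride 19 and comes back to the route at target 22. 5-Methoxyresorcinol F1 is converted with MOMCl and iPr2NEt into 1-methoxy-3,5-bis(methoxymethoxy)benzene F2. Directed ortho-lithiation between the two MOM ethers (n-BuLi, THF, 0 °C) and acylation with 19 at −78 °C should give [4-(benzyloxy)-2-methoxy-6-methylphenyl][4-methoxy-2,6-bis(methoxymethoxy)phenyl]methanone F3. HCl in methanol removes the MOM groups to give [4-(benzyloxy)-2-methoxy-6-methylphenyl](2,6-dihydroxy-4-methoxyphenyl)methanone F4. Aqueous formaldehyde (0.5 equiv) with catalytic base then joins two molecules at the equivalent ring-A carbons between OH and OMe, a phenol–formaldehyde condensation, to give the methylene-bridged bis(benzyl ether) F5. Hydrogenolysis as in step 12 gives 22.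

Step 11. The acyl group may return to the open para carbon C5. The Lewis acid may also strip benzyl groups, which then re-benzylate the electron-rich rings, or acid may cleave the diarylmethane bridge. The fallback replaces acyl migration by ortho-specific formylation and aryllithium addition. It sets out from bisphenol 14 and acid 18 and comes back at target 22. Magnesium-mediated ortho-formylation of 14 (MgCl2, Et3N, paraformaldehyde, MeCN, reflux) can only reach C1 and should give 3,3'-methylenebis[6-(benzyloxy)-2-hydroxy-4-methoxybenzaldehyde] F6. Benzylation (BnBr, K2CO3, DMF) gives 3,3'-methylenebis[2,6-bis(benzyloxy)-4-methoxybenzaldehyde] F7. Bromodecarboxylation of 18 (Bu4NBr3, K3PO4, MeCN) gives 5-(benzyloxy)-2-bromo-1-methoxy-3-methylbenzene F8. Bromine–lithium exchange on F8 (n-BuLi, THF, −78 °C) and addition to F7 gives the bis-carbinol F9 as a mixture of diastereomers. Dess–Martin oxidation removes both carbinol centres and gives the hexabenzyl bis-benzophenone F10. Hydrogenolysis as in step 12 gives 22.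

Step 4. The donor-activated propargylic bromide may ionise or be attacked at its oxygen-bearing alkyne carbon, bromide 7 may decompose on handling, and base may shift the product to an allenyne. The fallback brings in the bridge carbon as a carbinol, so that neither a propargylic halide nor a free skipped CH2 is needed. It sets out from methoxyacetylene 3 (as lithium acetylide 5) and comes back at bisphenol 14. Two equivalents of 5 add to ethyl formate to give 1,5-dimethoxypenta-1,4-diyn-3-ol F11. TBSCl and imidazole give tert-butyl[(1,5-dimethoxypenta-1,4-diyn-3-yl)oxy]dimethylsilane F12. Benzannulation of F12 with 11 under the conditions of step 6 should give 2,2'-{[(tert-butyldimethylsilyl)oxy]methylene}bis[5-(benzyloxy)-3-methoxyphenol] F13. Ionic hydrogenation of this doubly activated benzhydryl ether (Et3SiH, TFA, CH2Cl2, −20 °C) gives 14.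

Further compounds
F1 | step 6 | 5-methoxyresorcinol (5-methoxybenzene-1,3-diol) | COc1cc(O)cc(O)c1
F2 | step 6 | 1-methoxy-3,5-bis(methoxymethoxy)benzene | COCOc1cc(OC)cc(OCOC)c1
F3 | step 6 | [4-(benzyloxy)-2-methoxy-6-methylphenyl][4-methoxy-2,6-bis(methoxymethoxy)phenyl]methanone | COCOc1cc(OC)cc(OCOC)c1C(=O)c1c(C)cc(OCc2ccccc2)cc1OC
F4 | step 6 | [4-(benzyloxy)-2-methoxy-6-methylphenyl](2,6-dihydroxy-4-methoxyphenyl)methanone | COc1cc(O)c(C(=O)c2c(C)cc(OCc3ccccc3)cc2OC)c(O)c1
F5 | step 6 | 3,3'-methylenebis{[4-(benzyloxy)-2-methoxy-6-methylphenyl](2,6-dihydroxy-4-methoxyphenyl)methanone} | COc1cc(O)c(C(=O)c2c(C)cc(OCc3ccccc3)cc2OC)c(O)c1Cc1c(OC)cc(O)c(C(=O)c2c(C)cc(OCc3ccccc3)cc2OC)c1O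
F6 | step 11 | 3,3'-methylenebis[6-(benzyloxy)-2-hydroxy-4-methoxybenzaldehyde] | COc1cc(OCc2ccccc2)c(C=O)c(O)c1Cc1c(OC)cc(OCc2ccccc2)c(C=O)c1O
F7 | step 11 | 3,3'-methylenebis[2,6-bis(benzyloxy)-4-methoxybenzaldehyde] | COc1cc(OCc2ccccc2)c(C=O)c(OCc2ccccc2)c1Cc1c(OC)cc(OCc2ccccc2)c(C=O)c1OCc1ccccc1
F8 | step 11 | 5-(benzyloxy)-2-bromo-1-methoxy-3-methylbenzene | COc1cc(OCc2ccccc2)cc(C)c1Br
F9 | step 11 | 3,3'-methylenebis{[2,6-bis(benzyloxy)-4-methoxyphenyl][4-(benzyloxy)-2-methoxy-6-methylphenyl]methanol}, mixture of diastereomers | COc1cc(OCc2ccccc2)c(C(O)c2c(C)cc(OCc3ccccc3)cc2OC)c(OCc2ccccc2)c1Cc1c(OC)cc(OCc2ccccc2)c(C(O)c2c(C)cc(OCc3ccccc3)cc2OC)c1OCc1ccccc1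
F10 | step 11 | 3,3'-methylenebis{[2,6-bis(benzyloxy)-4-methoxyphenyl][4-(benzyloxy)-2-methoxy-6-methylphenyl]methanone} | COc1cc(OCc2ccccc2)c(C(=O)c2c(C)cc(OCc3ccccc3)cc2OC)c(OCc2ccccc2)c1Cc1c(OC)cc(OCc2ccccc2)c(C(=O)c2c(C)cc(OCc3ccccc3)cc2OC)c1OCc1ccccc1
F11 | step 4 | 1,5-dimethoxypenta-1,4-diyn-3-ol | COC#CC(O)C#COC
F12 | step 4 | tert-butyl[(1,5-dimethoxypenta-1,4-diyn-3-yl)oxy]dimethylsilane | COC#CC(O[Si](C)(C)C(C)(C)C)C#COC
F13 | step 4 | 2,2'-{[(tert-butyldimethylsilyl)oxy]methylene}bis[5-(benzyloxy)-3-methoxyphenol] | COc1cc(OCc2ccccc2)cc(O)c1C(O[Si](C)(C)C(C)(C)C)c1c(OC)cc(OCc2ccccc2)cc1O
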